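**Plan**

- Ring A is numbered C1 (benzoyl-bearing), C2 (OH), C3 (bridge carbon), C4 (OH), C5 (H), C6 (O-prenyl). The first cut is the bond from C3 to the bridging CH2, which gives benzophenone 10 and the Mannich base 15 of isobutyrylfilicinic acid. 15 goes back to phloroglucinol through aminomethylation, geminal C-methylation and Friedel–Crafts acylation.
- Ring A of 10 is then cut at the two ring bonds C1–C2 and C4–C5.
- Enabling feature: C5, C6 and C1 of ring A are the γ, β and α carbons of the O-prenyl enol ether of benzoylacetone (5). C2, C3 and C4, with their two hydroxyls, are a malonyl unit (7).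
- 5 is cut at its enol C–O bond to ynone 3 and prenol, and 3 at its acyl–alkyne bond.
- Forward order: open chain (steps 1–3), ring A by two C-acylations (step 4), filicinic ring by dearomatising methylation of an acylphloroglucinol (steps 5–6), methylene bridge last (steps 7–8).
- Stereochemistry: the target has no stereocentre; the enol ether geometries of 5, 6, 8 and 9 are erased when ring A aromatises.

Key step: step 4

Remark on the chemistry: keto and enol tautomers are counted as one compound. The filicinic ring is drawn in the tautomer of the target SMILES, and the cyclohexadienone that aromatises to 10 in step 4 is not numbered separately.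

**Route**

Step 1
Reactants: 1 N-methoxy-N-methylbenzamide; 2 1-propynylmagnesium bromide (CH3C≡CMgBr, 0.5 M in THF)
Product: 3 1-phenylbut-2-yn-1-one
Conditions: 2 (1.3 equiv), THF, 0 °C → rt; then 1 M HCl, 0 °C
Reagents that add atoms: none
Why: In this Weinreb ketone synthesis the chelated tetrahedral magnesium adduct should persist until the acidic quench, so the alkynyl Grignard reagent adds once and the ynone forms without over-addition.

Step 2
Reactants: 3 1-phenylbut-2-yn-1-one; 4 3-methylbut-2-en-1-ol (prenol)
Product: 5 (E)-3-[(3-methylbut-2-en-1-yl)oxy]-1-phenylbut-2-en-1-one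
Conditions: 4 (1.2 equiv), PMe3 (10 mol %), CH2Cl2, 0 °C → rt
Reagents that add atoms: none
Why: In this phosphine-catalysed oxa-Michael addition the PMe3–ynone zwitterion deprotonates the alcohol and the alkoxide chain adds to the β carbon, which should give the (E) vinylogous ester with the ether oxygen on the former alkyne carbon and hence an unambiguous constitution (any (Z) isomer converges in step 3).

Step 3
Reactants: 5 (E)-3-[(3-methylbut-2-en-1-yl)oxy]-1-phenylbut-2-en-1-one
Product: 6 (Z)-trimethyl({3-[(3-methylbut-2-en-1-yl)oxy]-1-phenylbuta-1,3-dien-1-yl}oxy)silane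
Conditions: LiN(iPr)2 (1.1 equiv, commercial solution), THF, −78 °C; Me3SiCl (1.2 equiv), −78 → 0 °C; solvent exchange to pentane, filtration under argon, no heating, used at once
Reagents that add atoms: chlorotrimethylsilane, C[Si](C)(C)Cl
Why: In this vinylogous silyl enol ether formation the aryl ketone has no α′ hydrogen, so the γ methyl group should be the only site deprotonated and the extended enolate should be trapped on oxygen by Me3SiCl.

Step 4
Reactants: 6 (Z)-trimethyl({3-[(3-methylbut-2-en-1-yl)oxy]-1-phenylbuta-1,3-dien-1-yl}oxy)silane; 7 malonyl dichloride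
Product: 10 (2,4-dihydroxy-6-prenyloxyphenyl)(phenyl)methanone, via keto acid chloride 8 (not isolated), via acylketene 9 (not isolated)
Conditions: 7 (1.05 equiv), CH2Cl2 (0.02 M), −78 → −20 °C, slow addition of 6; then Et3N (2.5 equiv), −78 °C → rt; aqueous citric acid work-up
Reagents that add atoms: none
Why: Proposed new method: the 1-silyloxy-3-alkoxydiene 6 should be acylated by one acid chloride of 7 at its terminal CH2 (a vinylogous Mukaiyama-type acylation that releases Me3SiCl and restores the vinylogous ester in 8), after which Et3N removes HCl from the β-keto acid chloride to give acylketene 9. Enolisation of 9 gives a dienylketene whose far terminus is the α carbon of the enol ether, and bond formation between that carbon and the ketene carbon followed by tautomerisation gives the phloroglucinol ring of 10. The closest known reaction types are the [3+3] cyclocondensations of 1,3-bis-silyl enol ethers with 1,3-dielectrophiles, the formation of 4-hydroxy-2-pyranones from silyl enol ethers and malonyl dichloride, the Claisen cyclisation of 3,5,7-triketo esters to acylphloroglucinols and the dienylketene ring closure that ends the Danheiser benzannulation; none has been shown with the dienol ether of a β-alkoxy enone and malonyl dichloride. Ring A closes in a 6-(enolendo)-exo-dig mode onto the ketene carbon, equivalent to a disrotatory 6π electrocyclisation, and no stereocentre is formed. The selectivity required is γ before α and carbon before oxygen: the terminal carbon of 6 is unhindered and receives electron density from both oxygens, only the α carbon can then reach the second acyl carbon through a six-membered transition state, the oxygen that would lactonise to a pyranone is held as the prenyl ether, and the competing aldol acceptor (the benzoyl carbonyl) is deactivated as a vinylogous ester. Since the ether oxygen is carried on the carbon that becomes C6, its place next to the benzoyl group is fixed before the ring exists.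

Step 5
Reactants: 11 phloroglucinol; 12 isobutyryl chloride
Product: 13 2-methyl-1-(2,4,6-trihydroxyphenyl)propan-1-one
Conditions: AlCl3 (4 equiv), 12 (1.05 equiv), CH2Cl2/MeNO2, 0 → 40 °C; ice/1 M HCl
Reagents that add atoms: none
Why: In this Friedel–Crafts acylation the symmetrical, strongly activated ring should be acylated once, because the first acyl group, chelated and complexed to AlCl3, deactivates the ring toward a second acylation.

Step 6
Reactants: 13 2-methyl-1-(2,4,6-trihydroxyphenyl)propan-1-one
Product: 14 isobutyrylfilicinic acid (3,5-dihydroxy-4,4-dimethyl-2-(2-methylpropanoyl)cyclohexa-2,5-dien-1-one)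
Conditions: NaOMe (3 equiv), MeI (2.2 equiv), MeOH, 0 °C → rt; 1 M HCl
Reagents that add atoms: iodomethane, CI
Why: In this dearomatising geminal C-methylation the phenoxide should be alkylated twice at one ring carbon, the second methylation breaking aromaticity to leave the vinylogous acid, with the MeI stoichiometry limiting under- and over-methylation.

Step 7
Reactants: 14 isobutyrylfilicinic acid
Product: 15 2-[(dimethylamino)methyl]-3,5-dihydroxy-4,4-dimethyl-6-(2-methylpropanoyl)cyclohexa-2,5-dien-1-one
Conditions: CH2(NMe2)2 (1.5 equiv), CH2Cl2, 0 °C → rt, 14 added slowly to the aminal; evaporation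
Reagents that add atoms: bis(dimethylamino)methane, CN(C)CN(C)C
Why: In this Mannich reaction the strongly acidic enolic triketone should protonate the aminal to release CH2=NMe2+, which is captured at the only unsubstituted enolic ring carbon, while the excess aminal suppresses the methylene-bridged dimer.

Step 8
Reactants: 10 (2,4-dihydroxy-6-prenyloxyphenyl)(phenyl)methanone; 15 Mannich base of isobutyrylfilicinic acid
Product: 16 sarothralin
Conditions: 15 (1.0–1.1 equiv) added in portions, 1,4-dioxane, 80 °C, argon sweep; aqueous citric acid work-up
Reagents that add atoms: none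
Why: In this elimination–Michael sequence (quinone-methide-type alkylation of a phenol by a Mannich base) 15 should lose Me2NH on warming to give the 6-methylene trione, which ring A of 10 should attack at C3 between its two hydroxyls, because C5 is screened by the prenyloxy CH2 turned toward it by the benzoyl group and has only one flanking hydrogen-bond-donating OH.

**Compound list**

1 | N-methoxy-N-methylbenzamide | CON(C)C(=O)c1ccccc1 | starting material
2 | 1-propynylmagnesium bromide | CC#C[Mg]Br | starting material
3 | 1-phenylbut-2-yn-1-one | CC#CC(=O)c1ccccc1 | intermediate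
4 | 3-methylbut-2-en-1-ol (prenol) | CC(C)=CCO | starting material
5 | (E)-3-[(3-methylbut-2-en-1-yl)oxy]-1-phenylbut-2-en-1-one | C/C(OCC=C(C)C)=C\C(=O)c1ccccc1 | intermediate
6 | (Z)-trimethyl({3-[(3-methylbut-2-en-1-yl)oxy]-1-phenylbuta-1,3-dien-1-yl}oxy)silane | C=C(OCC=C(C)C)/C=C(\O[Si](C)(C)C)c1ccccc1 | intermediate
7 | malonyl dichloride | O=C(Cl)CC(Cl)=O | starting material
8 | (E)-5-[(3-methylbut-2-en-1-yl)oxy]-3,7-dioxo-7-phenylhept-5-enoyl chloride | O=C(Cl)CC(=O)C/C(OCC=C(C)C)=C\C(=O)c1ccccc1 | intermediate
9 | (E)-3-[(3-methylbut-2-en-1-yl)oxy]-1-phenylhepta-2,6-diene-1,5,7-trione (acylketene) | O=C=CC(=O)C/C(OCC=C(C)C)=C\C(=O)c1ccccc1 | intermediate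
10 | (2,4-dihydroxy-6-prenyloxyphenyl)(phenyl)methanone (2,4-dihydroxy-6-prenyloxybenzophenone) | CC(C)=CCOc1cc(O)cc(O)c1C(=O)c1ccccc1 | intermediate
11 | phloroglucinol | Oc1cc(O)cc(O)c1 | starting material
12 | isobutyryl chloride | CC(C)C(Cl)=O | starting material
13 | 2-methyl-1-(2,4,6-trihydroxyphenyl)propan-1-one | CC(C)C(=O)c1c(O)cc(O)cc1O | intermediate
14 | isobutyrylfilicinic acid | CC(C)C(=O)C1=C(O)C(C)(C)C(O)=CC1=O | intermediate
15 | 2-[(dimethylamino)methyl]-3,5-dihydroxy-4,4-dimethyl-6-(2-methylpropanoyl)cyclohexa-2,5-dien-1-one | CC(C)C(=O)C1=C(O)C(C)(C)C(O)=C(CN(C)C)C1=O | intermediate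
16 | sarothralin | CC(C)=CCOc1cc(O)c(CC2=C(O)C(C)(C)C(=O)C(C(=O)C(C)C)=C2O)c(O)c1C(=O)c1ccccc1 | target

**Step count and risks**

Total steps: 8. Longest linear sequence: 5 steps (1, 2, 3, 4, 8); the filicinic branch (5, 6, 7) joins at step 8.

Steps most likely to fail:

1. Step 4. The diene may be acylated at its internal α carbon or on oxygen, the acylketene may oligomerise, or the prenyl group may be lost through lactonisation to a pyranone. The fallback uses known chemistry, sets out from phloroglucinol 11 and returns at 10. Friedel–Crafts benzoylation of 11 (benzoyl chloride, AlCl3) should give 2,4,6-trihydroxybenzophenone F1. Silylation with tBuMe2SiCl (2.1 equiv) and imidazole should cap the para hydroxyl and one ortho hydroxyl, leaving the ketone-chelated one free, to give [2-hydroxy-4,6-bis(tert-butyldimethylsilyloxy)phenyl](phenyl)methanone F2. Mitsunobu etherification of the remaining phenol with prenol 4 (PPh3, diisopropyl azodicarboxylate) should give [2-prenyloxy-4,6-bis(tert-butyldimethylsilyloxy)phenyl](phenyl)methanone F3. Bu4NF buffered with AcOH (THF, 0 °C) then removes both silyl groups to give 10.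

2. Step 8. Ring A may be attacked through its other free position (C5) or alkylated twice, or the Mannich base may self-condense. The fallback fixes the bridge carbon on ring A first, sets out from 10 and returns at 16. Silylation of the non-chelated 4-hydroxyl (tBuMe2SiCl, imidazole) should give [2-hydroxy-6-prenyloxy-4-(tert-butyldimethylsilyloxy)phenyl](phenyl)methanone F4. Ortho-specific formylation of the one remaining phenol (MgCl2, Et3N, paraformaldehyde, MeCN, reflux) can only occur at C3 and should give 3-benzoyl-2-hydroxy-4-prenyloxy-6-(tert-butyldimethylsilyloxy)benzaldehyde F5. Three-component reductive alkylation of 14 with F5 (Hantzsch ester, L-proline cat., CH2Cl2, rt) should give 4-O-(tert-butyldimethylsilyl)sarothralin F6. Bu4NF/AcOH then gives 16. This path does not need 15.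

3. Step 7. The Mannich base may eliminate Me2NH prematurely and be captured by unreacted 14, so that the material drains into the symmetrical methylene-bridged dimer. The fallback makes that dimer on purpose as the methylene donor, sets out from 14 and returns at 16. Treating 14 with aqueous formaldehyde (0.5 equiv, EtOH, rt) should give methylenebis(isobutyrylfilicinic acid) F7. Base-mediated exchange of F7 with 10 (rottlerone change; K2CO3, MeOH, 50 °C) should then transfer one filicinic-CH2 unit to C3 of 10 to give 16, with 14 recovered for recycling.

**Further compounds**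

F1 | step 4 | 2,4,6-trihydroxybenzophenone | O=C(c1ccccc1)c1c(O)cc(O)cc1O
F2 | step 4 | [2-hydroxy-4,6-bis(tert-butyldimethylsilyloxy)phenyl](phenyl)methanone | CC(C)(C)[Si](C)(C)Oc1cc(O)c(C(=O)c2ccccc2)c(O[Si](C)(C)C(C)(C)C)c1
F3 | step 4 | [2-prenyloxy-4,6-bis(tert-butyldimethylsilyloxy)phenyl](phenyl)methanone | CC(C)=CCOc1cc(O[Si](C)(C)C(C)(C)C)cc(O[Si](C)(C)C(C)(C)C)c1C(=O)c1ccccc1
F4 | step 8 | [2-hydroxy-6-prenyloxy-4-(tert-butyldimethylsilyloxy)phenyl](phenyl)methanone | CC(C)=CCOc1cc(O[Si](C)(C)C(C)(C)C)cc(O)c1C(=O)c1ccccc1
F5 | step 8 | 3-benzoyl-2-hydroxy-4-prenyloxy-6-(tert-butyldimethylsilyloxy)benzaldehyde | CC(C)=CCOc1cc(O[Si](C)(C)C(C)(C)C)c(C=O)c(O)c1C(=O)c1ccccc1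
F6 | step 8 | 4-O-(tert-butyldimethylsilyl)sarothralin | CC(C)=CCOc1cc(O[Si](C)(C)C(C)(C)C)c(CC2=C(O)C(C)(C)C(=O)C(C(=O)C(C)C)=C2O)c(O)c1C(=O)c1ccccc1
F7 | step 7 | methylenebis(isobutyrylfilicinic acid) | CC(C)C(=O)C1=C(O)C(C)(C)C(O)=C(CC2=C(O)C(C)(C)C(=O)C(C(=O)C(C)C)=C2O)C1=O
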